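**Strategy.** Everything rests on cutting the bond between C3' of the 2',4',6'-trihydroxyphenyl (A) ring of the dihydrochalcone and the benzylic methine of the 1,4-diaryl-2,3-dimethylbutane chain. One chiral-phosphoric-acid-catalysed Friedel–Crafts 1,6-addition joins the unprotected dihydrochalcone to a para-quinone methide released from a 4-hydroxybenzylic alcohol, sets the benzylic stereocentre and delivers the target directly. It exploits the para-OH of the phenyl ring on that methine (quinone-methide handle) and the OH-flanked, symmetry-equivalent C3'/C5' positions of the A ring. The precursor alcohol (either carbinol epimer) carries both methyl stereocentres, relayed by a trans-selective lactone methylation from purchased (R)-β-methyl-γ-butyrolactone.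

Key step: step 8

Remark 1: (R)-4-methyldihydrofuran-2(3H)-one is taken as a catalogue compound of high enantiomeric purity.
Remark 2: The handedness of TRIP in step 8 is not assigned in advance; which antipode is matched to the (R)-configured benzylic carbon cannot be predicted with confidence for this nucleophile and would be settled by one trial with each antipode, with nothing else changed.

Step 1
Reactants: 1 phloroglucinol (benzene-1,3,5-triol); 2 3-(4-methoxyphenyl)propanoic acid
Product: 3 1-(2,4,6-trihydroxyphenyl)-3-(4-methoxyphenyl)propan-1-one (2',4',6'-trihydroxy-4-methoxydihydrochalcone)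
Conditions: BF3·OEt2 (as medium), 85 °C; aq. NaOAc
Reagents that add atoms: none
Why: Friedel–Crafts acylation of the very nucleophilic phloroglucinol by the BF3-activated acid should stop after one acylation, because the chelated aryl ketone is deactivated and all three ring C–H positions are equivalent.

Step 2
Reactants: 4 (R)-4-methyldihydrofuran-2(3H)-one
Product: 6 (3R,4R)-3,4-dimethyldihydrofuran-2(3H)-one (trans), via lithium enolate 5 (not isolated)
Conditions: LDA, THF, −78 °C; MeI, −78 → −40 °C
Reagents that add atoms: iodomethane, CI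
Why: Kinetic lactone enolate alkylation in which iodomethane approaches the face opposite the neighbouring C4 methyl group, so the new C3 centre should form mainly trans (3R), as is usual for β-substituted γ-butyrolactone enolates.

Step 3
Reactants: 6 (3R,4R)-3,4-dimethyldihydrofuran-2(3H)-one
Product: 8 ethyl (2R,3R)-4-bromo-2,3-dimethylbutanoate, via bromo acid 7 (not isolated)
Conditions: dry HBr, EtOH, 0 °C → rt
Reagents that add atoms: hydrogen bromide, Br; ethanol, CCO
Why: Acidic alkyl–oxygen cleavage of the lactone by bromide (SN2 at the primary C5) followed by Fischer esterification, the classical conversion of γ-butyrolactones into ethyl 4-bromobutanoates, touches neither stereocentre.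

Step 4
Reactants: 8 ethyl (2R,3R)-4-bromo-2,3-dimethylbutanoate; 9 (4-bromophenoxy)(tert-butyl)dimethylsilane
Product: 10 ethyl (2R,3S)-4-[4-(tert-butyldimethylsilyloxy)phenyl]-2,3-dimethylbutanoate
Conditions: NiI2 (cat.), 4,4'-di-tert-butyl-2,2'-bipyridine (cat.), NaI (cat.), pyridine (cat.), Zn dust, DMPU, 60 °C
Reagents that add atoms: none
Why: Nickel-catalysed reductive cross-electrophile coupling of a primary alkyl bromide with an aryl bromide forms the C(sp3)–C(sp2) bond without an organometallic reagent that would attack the ester, and the reacting carbon is not a stereocentre (the descriptor at C3 changes only by priority).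

Step 5
Reactants: 10 ethyl (2R,3S)-4-[4-(tert-butyldimethylsilyloxy)phenyl]-2,3-dimethylbutanoate
Product: 11 (2R,3S)-4-[4-(tert-butyldimethylsilyloxy)phenyl]-2,3-dimethylbutanal
Conditions: DIBAL-H, CH2Cl2, −78 °C; MeOH, then aq. Rochelle salt; used at once
Reagents that add atoms: none
Why: Partial ester reduction with DIBAL-H at −78 °C should stop at the aluminium hemiacetal, which releases the aldehyde only on work-up, and the α-stereocentre is kept by avoiding base and storage.

Step 6
Reactants: 11 (2R,3S)-4-[4-(tert-butyldimethylsilyloxy)phenyl]-2,3-dimethylbutanal; 9 (4-bromophenoxy)(tert-butyl)dimethylsilane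
Product: 13 (2R,3S)-1,4-bis[4-(tert-butyldimethylsilyloxy)phenyl]-2,3-dimethylbutan-1-ol (both C1 epimers), via aryl Grignard reagent 12 (not isolated)
Conditions: 9, Mg, THF, rt; then 11, −78 → 0 °C; aq. NH4Cl
Reagents that add atoms: none
Why: Grignard formation and 1,2-addition to the aldehyde; the new carbinol centre needs no control (a Felkin–Anh-biased epimer mixture is expected) because it is erased in step 8.

Step 7
Reactants: 13 (2R,3S)-1,4-bis[4-(tert-butyldimethylsilyloxy)phenyl]-2,3-dimethylbutan-1-ol
Product: 14 4-[(2R,3S)-1-hydroxy-4-(4-hydroxyphenyl)-2,3-dimethylbutyl]phenol (both C1 epimers)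
Conditions: TBAF, AcOH, THF, 0 °C
Reagents that add atoms: none
Why: Fluoride cleavage of both aryl silyl ethers, buffered with acetic acid so that the para-hydroxybenzylic alcohol is neither ionised nor eliminated.

Step 8
Reactants: 14 4-[(2R,3S)-1-hydroxy-4-(4-hydroxyphenyl)-2,3-dimethylbutyl]phenol; 3 1-(2,4,6-trihydroxyphenyl)-3-(4-methoxyphenyl)propan-1-one
Product: 16 1-{3-[(1R,2R,3S)-1,4-bis(4-hydroxyphenyl)-2,3-dimethylbutyl]-2,4,6-trihydroxyphenyl}-3-(4-methoxyphenyl)propan-1-one (CNP0193401.1), via para-quinone methide 15 (not isolated)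
Conditions: TRIP (10 mol%, enantiomer giving 16), 3 (3 equiv), 4 Å MS, CH2Cl2–EtOAc (4:1), 0 °C → rt
Reagents that add atoms: none
Why: The phosphoric acid activates the benzylic OH of 14, water leaves, and the para-quinone methide 15 stays hydrogen-bonded to the chiral phosphate through its carbonyl oxygen while the P=O oxygen binds a phenolic OH of 3; C3' of 3 then adds to the exocyclic methine carbon (Friedel–Crafts 1,6-addition) and both rings rearomatise. The closest known reaction type is the chiral-phosphoric-acid-catalysed 1,6-addition of phenols and naphthols to para-quinone methides generated in situ from para-hydroxybenzyl alcohols. No ring is closed. The new benzylic stereocentre (R) is set under catalyst control, the ion-paired phosphate shielding one face of the planar methine; both epimers of 14 converge on the same 15, and the neighbouring centre exerts only a small bias (methyl versus sec-alkyl in the A(1,3)-locked conformer). The step needs C- over O-alkylation and mono-alkylation (secured by the two OH groups flanking the equivalent C3'/C5' positions and by the excess of 3), attack by 3 and not by the chain's own phenol rings (the ring position that could close a tetralin is meta to its OH), and retention of the adjacent methyl-bearing centre (its C–H lies in the nodal plane of the methide π system in the preferred conformer, which disfavours tautomerisation to the vinylphenol).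

**Compound list**

1 | phloroglucinol (benzene-1,3,5-triol) | Oc1cc(O)cc(O)c1 | starting material
2 | 3-(4-methoxyphenyl)propanoic acid | COc1ccc(CCC(=O)O)cc1 | starting material
3 | 1-(2,4,6-trihydroxyphenyl)-3-(4-methoxyphenyl)propan-1-one | COc1ccc(CCC(=O)c2c(O)cc(O)cc2O)cc1 | intermediate
4 | (R)-4-methyldihydrofuran-2(3H)-one | O=C1C[C@@H](C)CO1 | starting material
5 | lithium (4R)-4-methyl-4,5-dihydrofuran-2-olate (lithium enolate of 4) | [Li+].[O-]C1=C[C@@H](C)CO1 | intermediate (not isolated)
6 | (3R,4R)-3,4-dimethyldihydrofuran-2(3H)-one | O=C1[C@H](C)[C@@H](C)CO1 | intermediate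
7 | (2R,3R)-4-bromo-2,3-dimethylbutanoic acid | OC(=O)[C@H](C)[C@@H](C)CBr | intermediate (not isolated)
8 | ethyl (2R,3R)-4-bromo-2,3-dimethylbutanoate | CCOC(=O)[C@H](C)[C@@H](C)CBr | intermediate
9 | (4-bromophenoxy)(tert-butyl)dimethylsilane | CC(C)(C)[Si](C)(C)Oc1ccc(Br)cc1 | starting material
10 | ethyl (2R,3S)-4-[4-(tert-butyldimethylsilyloxy)phenyl]-2,3-dimethylbutanoate | CCOC(=O)[C@H](C)[C@@H](C)Cc1ccc(O[Si](C)(C)C(C)(C)C)cc1 | intermediate
11 | (2R,3S)-4-[4-(tert-butyldimethylsilyloxy)phenyl]-2,3-dimethylbutanal | O=C[C@H](C)[C@@H](C)Cc1ccc(O[Si](C)(C)C(C)(C)C)cc1 | intermediate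
12 | [4-(tert-butyldimethylsilyloxy)phenyl]magnesium bromide | Br[Mg]c1ccc(O[Si](C)(C)C(C)(C)C)cc1 | intermediate (not isolated)
13 | (2R,3S)-1,4-bis[4-(tert-butyldimethylsilyloxy)phenyl]-2,3-dimethylbutan-1-ol, both C1 epimers | OC(c1ccc(O[Si](C)(C)C(C)(C)C)cc1)[C@H](C)[C@@H](C)Cc1ccc(O[Si](C)(C)C(C)(C)C)cc1 | intermediate
14 | 4-[(2R,3S)-1-hydroxy-4-(4-hydroxyphenyl)-2,3-dimethylbutyl]phenol, both C1 epimers | OC(c1ccc(O)cc1)[C@H](C)[C@@H](C)Cc1ccc(O)cc1 | intermediate
15 | 4-[(2R,3S)-4-(4-hydroxyphenyl)-2,3-dimethylbutylidene]cyclohexa-2,5-dien-1-one | O=C1C=CC(=C[C@H](C)[C@@H](C)Cc2ccc(O)cc2)C=C1 | intermediate (not isolated)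
16 | 1-{3-[(1R,2R,3S)-1,4-bis(4-hydroxyphenyl)-2,3-dimethylbutyl]-2,4,6-trihydroxyphenyl}-3-(4-methoxyphenyl)propan-1-one | COc1ccc(CCC(=O)c2c(O)cc(O)c([C@@H](c3ccc(O)cc3)[C@H](C)[C@@H](C)Cc3ccc(O)cc3)c2O)cc1 | target

**Count.** Total steps: 8. Longest linear sequence: 7 steps (steps 2–8, from 4 to 16).

**Steps most likely to fail**

1. Step 8. What may go wrong: poor facial selectivity at the benzylic carbon, because the catalyst has to override the weak substrate bias, which by the A(1,3) model points to the other face. Configuration at the adjacent methyl-bearing carbon may also be lost through quinone methide–vinylphenol tautomerisation, and a second alkylation may occur at C5'. The fallback reverses the order in which the two aryl groups reach the benzylic carbon; it sets out from 3 and 11 and comes back at 16, so steps 6 and 7 are not needed. Acid-mediated three-component condensation of 3, 11 and p-toluenesulfinic acid (HCO2H–H2O, rt) should give the benzylic sulfone F1, in which the bond between ring carbon C3' and the benzylic carbon already exists. K2CO3 then expels sulfinate to an ortho-quinone methide of the A ring, and Rh(I)-catalysed 1,4-addition of 4-hydroxyphenylboronic acid should give the mono-silyl ether of the target F2. In this ortho-quinone methide the incoming group is the aryl ring, so attack anti to the sec-alkyl arm of the A(1,3)-locked conformer corresponds to the (1R,2R) relationship, and substrate control works for the target instead of against it. TBAF/AcOH converts F2 into 16.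

2. Step 4. What may go wrong: slow capture of the β-branched primary alkyl radical at nickel, leading to reduction or dimerisation of the bromide, biaryl formation, or thermal relactonisation of the γ-bromo ester. The fallback sets out from 6 and comes back at 11, replacing steps 3–5. It uses the pseudo-C2 symmetry of the trans-2,3-dimethylbutane-1,4-diyl unit, which lets the two termini of 6 exchange roles. Addition of Grignard reagent 12 (1 equiv, THF, −78 °C) to the lactone carbonyl should give the γ-hydroxy aryl ketone F3. Ionic hydrogenation (Et3SiH, TFA, CH2Cl2, 0 °C) removes the benzylic oxygen to give the primary alcohol F4. Dess–Martin oxidation gives 11, the same enantiomer as from step 5.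

3. Step 5. What may go wrong: over-reduction to the primary alcohol, and epimerisation of the α-stereocentre of the aldehyde during work-up or handling. The fallback sets out from 10 and comes back at 13, replacing steps 5 and 6, and avoids the aldehyde altogether. Me2AlN(OMe)Me (from AlMe3 and MeONHMe·HCl, CH2Cl2) gives the Weinreb amide F5. Addition of 12 (THF, 0 °C) gives the aryl ketone F6 without over-addition (Weinreb ketone synthesis). NaBH4 in MeOH reduces F6 to 13 as the epimer mixture.

**Further compounds**

F1 | step 8 | 1-{3-[(2R,3S)-4-[4-(tert-butyldimethylsilyloxy)phenyl]-2,3-dimethyl-1-(4-methylbenzenesulfonyl)butyl]-2,4,6-trihydroxyphenyl}-3-(4-methoxyphenyl)propan-1-one, both C1 epimers | COc1ccc(CCC(=O)c2c(O)cc(O)c(C(S(=O)(=O)c3ccc(C)cc3)[C@H](C)[C@@H](C)Cc3ccc(O[Si](C)(C)C(C)(C)C)cc3)c2O)cc1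
F2 | step 8 | 1-{3-[(1R,2R,3S)-4-[4-(tert-butyldimethylsilyloxy)phenyl]-1-(4-hydroxyphenyl)-2,3-dimethylbutyl]-2,4,6-trihydroxyphenyl}-3-(4-methoxyphenyl)propan-1-one | COc1ccc(CCC(=O)c2c(O)cc(O)c([C@@H](c3ccc(O)cc3)[C@H](C)[C@@H](C)Cc3ccc(O[Si](C)(C)C(C)(C)C)cc3)c2O)cc1
F3 | step 4 | (2R,3R)-1-[4-(tert-butyldimethylsilyloxy)phenyl]-4-hydroxy-2,3-dimethylbutan-1-one | O=C(c1ccc(O[Si](C)(C)C(C)(C)C)cc1)[C@H](C)[C@@H](C)CO
F4 | step 4 | (2R,3S)-4-[4-(tert-butyldimethylsilyloxy)phenyl]-2,3-dimethylbutan-1-ol | OC[C@H](C)[C@@H](C)Cc1ccc(O[Si](C)(C)C(C)(C)C)cc1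
F5 | step 5 | (2R,3S)-4-[4-(tert-butyldimethylsilyloxy)phenyl]-N-methoxy-N,2,3-trimethylbutanamide | CON(C)C(=O)[C@H](C)[C@@H](C)Cc1ccc(O[Si](C)(C)C(C)(C)C)cc1
F6 | step 5 | (2R,3S)-1,4-bis[4-(tert-butyldimethylsilyloxy)phenyl]-2,3-dimethylbutan-1-one | O=C(c1ccc(O[Si](C)(C)C(C)(C)C)cc1)[C@H](C)[C@@H](C)Cc1ccc(O[Si](C)(C)C(C)(C)C)cc1
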